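**Retrosynthetic overview** (germacrane numbering: carbocycle C1–C10, lactone O–C6/C7/C11/C12, C13 on C11, C14 on C10, C15 on C4)

- Endgame: the C8–O ester comes from a carbodiimide coupling with silyl-protected 4-hydroxytiglic acid, C11 from 1,4-reduction of a C11=C13 α-methylene lactone, then global desilylation.
- Key disconnection C7–C8: intramolecular Nozaki–Hiyama allylation of a C8 aldehyde by the allylchromium made from a 3-(bromomethyl)butenolide (C13–Br, C11=C7). It closes the ten-membered ring onto the finished γ-lactone, sets C7 and C8, and unveils the α-methylene lactone.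
- Enabling feature: the C8 carbinol sits on C7, the lactone β-carbon, so O–C8–C7–C11(–C13) is a homoallylic-alcohol retron once the lactone is taken to the 11,13-dehydro level. The butenolide ring locks the allyl geometry, and C6 is the only stereocentre the precursor needs.
- Precursor: butenolide by acylation/ring-closing metathesis; C6 by catalytic asymmetric alkynylation of crotonaldehyde; C4=C5/C15 by trans-hydroalumination–iodination and Stille hydroxymethylation; ring-cis C1=C10 by syn-carbocupration of a 2-ynoate; C2–C3 by propargyl alkylation.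
- Ring order: γ-lactone first (step 12), cyclodeca-1(10),4-diene last (step 15).

Key step: step 15

Remark: the SMILES is read as the (3S,3aR,4S,6Z,10Z,11aR) isomer, i.e. ring-cis C1=C10, ring-trans C4=C5, 6α,12-olide, 8α-acyloxy, 11α-methyl; the route is built for exactly this geometry.

**Step 1**
Reactants: 1 4-[(tert-butyldimethylsilyl)oxy]but-1-yne
Product: 3 methyl 5-[(tert-butyldimethylsilyl)oxy]pent-2-ynoate, via lithium acetylide 2 (not isolated)
Conditions: n-BuLi, THF, −78 °C; ClCO2Me, −78 → 0 °C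
Reagents that add atoms: methyl chloroformate, COC(=O)Cl; n-butyllithium, [Li]CCCC (lithium of 2 only)
Why: C-acylation of a lithium acetylide with a chloroformate is the standard entry to 2-ynoates; no stereocentre is formed.

**Step 2**
Reactants: 3 methyl 5-[(tert-butyldimethylsilyl)oxy]pent-2-ynoate
Product: 4 methyl (2Z)-5-[(tert-butyldimethylsilyl)oxy]-3-methylpent-2-enoate
Conditions: Me2CuLi (MeLi, CuI), THF, −78 °C; aq. NH4Cl at −78 °C
Reagents that add atoms: lithium dimethylcuprate, [Li+].C[Cu-]C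
Why: syn-carbocupration of the ynoate (cuprate conjugate addition) with a cold quench should place the new methyl (C14) trans to the ester carbon (C2), so C9 and C2 end up cis, the ring-cis C1=C10 geometry.

**Step 3**
Reactants: 4 methyl (2Z)-5-[(tert-butyldimethylsilyl)oxy]-3-methylpent-2-enoate
Product: 5 (2Z)-5-[(tert-butyldimethylsilyl)oxy]-3-methylpent-2-en-1-ol
Conditions: DIBAL-H, CH2Cl2, −78 °C; Rochelle salt
Reagents that add atoms: none
Why: DIBAL-H 1,2-reduction of an enoate to the allylic alcohol should keep the olefin geometry.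

**Step 4**
Reactants: 5 (2Z)-5-[(tert-butyldimethylsilyl)oxy]-3-methylpent-2-en-1-ol
Product: 6 (3Z)-5-bromo-1-[(tert-butyldimethylsilyl)oxy]-3-methylpent-3-ene
Conditions: CBr4, PPh3, CH2Cl2, 0 °C
Reagents that add atoms: carbon tetrabromide, BrC(Br)(Br)Br
Why: Appel bromination of a primary allylic alcohol proceeds by SN2 at low temperature without allylic transposition or Z/E loss.

**Step 5**
Reactants: 6 (3Z)-5-bromo-1-[(tert-butyldimethylsilyl)oxy]-3-methylpent-3-ene; 7 1-(trimethylsilyl)propyne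
Product: 9 (3Z)-1-[(tert-butyldimethylsilyl)oxy]-3-methyl-8-(trimethylsilyl)oct-3-en-7-yne, via 3-lithio-1-(trimethylsilyl)propyne 8 (not isolated)
Conditions: 7, n-BuLi, THF, −78 °C; then 6, −78 → −20 °C
Reagents that add atoms: n-butyllithium, [Li]CCCC (lithium of 8 only; no atom stays in 9)
Why: SN2 alkylation of silyl-capped propargyllithium with a primary allylic bromide makes the C2–C3 bond, the silyl group steering propargyl over allenyl attack.

**Step 6**
Reactants: 9 (3Z)-1-[(tert-butyldimethylsilyl)oxy]-3-methyl-8-(trimethylsilyl)oct-3-en-7-yne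
Product: 10 (3Z)-1-[(tert-butyldimethylsilyl)oxy]-3-methyloct-3-en-7-yne
Conditions: K2CO3, MeOH, rt
Reagents that add atoms: none
Why: base-mediated protodesilylation of an alkynylsilane leaves the alkyl TBS ether intact.

**Step 7**
Reactants: 10 (3Z)-1-[(tert-butyldimethylsilyl)oxy]-3-methyloct-3-en-7-yne; 11 (E)-but-2-enal
Product: 13 (2E,4S,9Z)-12-[(tert-butyldimethylsilyl)oxy]-10-methyldodeca-2,9-dien-5-yn-4-ol, via alkynyl(methyl)zinc 12 (not isolated)
Conditions: Me2Zn, ProPhenol (10 mol%, the antipode that gives the 4S carbinol), Ph3P=O (20 mol%), 11 in excess, toluene, 4 °C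
Reagents that add atoms: dimethylzinc, C[Zn]C (zinc and methyl of 12 only; no atom stays in 13)
Why: dinuclear zinc–ProPhenol catalysed enantioselective alkynylation of an enal (1,2-addition) sets C6 by catalyst face selection; the sense is to be confirmed by Mosher ester analysis before going on.

**Step 8**
Reactants: 13 (2E,4S,9Z)-12-[(tert-butyldimethylsilyl)oxy]-10-methyldodeca-2,9-dien-5-yn-4-ol
Product: 15 (2E,4S,5Z,9Z)-12-[(tert-butyldimethylsilyl)oxy]-6-iodo-10-methyldodeca-2,5,9-trien-4-ol, via alkenyl(alkoxy)aluminate 14 (not isolated)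
Conditions: Red-Al, THF, 0 °C; EtOAc; I2, −78 °C
Reagents that add atoms: iodine, II; Red-Al, [Na+].COCCO[AlH2-]OCCOC (sodium, aluminium and 2-methoxyethoxy groups of 14 only)
Why: hydroxyl-directed trans-hydroalumination of the propargylic alcohol followed by iodinolysis with retention should give the γ-iodo allylic alcohol with iodine cis to C6 and the C3 chain trans, the ring-trans C4=C5 geometry.

**Step 9**
Reactants: 15 (2E,4S,5Z,9Z)-12-[(tert-butyldimethylsilyl)oxy]-6-iodo-10-methyldodeca-2,5,9-trien-4-ol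
Product: 16 (2E,4S,5Z,9Z)-12-[(tert-butyldimethylsilyl)oxy]-6-(hydroxymethyl)-10-methyldodeca-2,5,9-trien-4-ol
Conditions: Bu3SnCH2OH, Pd(PPh3)4 (5 mol%), 1,4-dioxane, 90 °C
Reagents that add atoms: (tributylstannyl)methanol, OC[Sn](CCCC)(CCCC)CCCC
Why: Stille hydroxymethylation of an alkenyl iodide proceeds with retention of geometry and installs C15 cis to C6.

**Step 10**
Reactants: 16 (2E,4S,5Z,9Z)-12-[(tert-butyldimethylsilyl)oxy]-6-(hydroxymethyl)-10-methyldodeca-2,5,9-trien-4-ol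
Product: 17 (2E,4S,5Z,9Z)-12-[(tert-butyldimethylsilyl)oxy]-6-{[(tert-butyldiphenylsilyl)oxy]methyl}-10-methyldodeca-2,5,9-trien-4-ol
Conditions: TBDPSCl, imidazole, CH2Cl2, 0 °C
Reagents that add atoms: tert-butyl(chloro)diphenylsilane, CC(C)(C)[Si](Cl)(c1ccccc1)c1ccccc1
Why: silylation should be selective for the primary allylic hydroxyl over the hindered secondary bis-allylic one.

**Step 11**
Reactants: 17 (2E,4S,5Z,9Z)-12-[(tert-butyldimethylsilyl)oxy]-6-{[(tert-butyldiphenylsilyl)oxy]methyl}-10-methyldodeca-2,5,9-trien-4-ol; 18 2-(bromomethyl)prop-2-enoic acid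
Product: 20 (2E,4S,5Z,9Z)-12-[(tert-butyldimethylsilyl)oxy]-6-{[(tert-butyldiphenylsilyl)oxy]methyl}-10-methyldodeca-2,5,9-trien-4-yl 2-(bromomethyl)prop-2-enoate, via 2-(bromomethyl)prop-2-enoyl chloride 19 (not isolated)
Conditions: 18, (COCl)2, cat. DMF, CH2Cl2, 0 °C → rt, concentrate; then 17, 2,6-lutidine, CH2Cl2, −20 → 0 °C
Reagents that add atoms: oxalyl chloride, O=C(Cl)C(Cl)=O (chlorine of 19 only; no atom stays in 20)
Why: O-acylation with an acid chloride and a hindered, non-nucleophilic base avoids the SN2′ amination that nucleophilic acylation catalysts cause on bromomethyl acrylates; C6 is untouched.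

**Step 12**
Reactants: 20 (2E,4S,5Z,9Z)-12-[(tert-butyldimethylsilyl)oxy]-6-{[(tert-butyldiphenylsilyl)oxy]methyl}-10-methyldodeca-2,5,9-trien-4-yl 2-(bromomethyl)prop-2-enoate
Product: 21 (5R)-3-(bromomethyl)-5-[(1Z,5Z)-8-[(tert-butyldimethylsilyl)oxy]-2-{[(tert-butyldiphenylsilyl)oxy]methyl}-6-methylocta-1,5-dien-1-yl]furan-2(5H)-one
Conditions: Grubbs II (10 mol%), CH2Cl2, 40 °C, 5 mM
Reagents that add atoms: none
Why: ring-closing metathesis between the propenyl group and the acrylate olefin closes the butenolide (the first ring) with loss of propene; the trisubstituted chain olefins are too hindered to compete.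

**Step 13**
Reactants: 21 (5R)-3-(bromomethyl)-5-[(1Z,5Z)-8-[(tert-butyldimethylsilyl)oxy]-2-{[(tert-butyldiphenylsilyl)oxy]methyl}-6-methylocta-1,5-dien-1-yl]furan-2(5H)-one
Product: 22 (5R)-3-(bromomethyl)-5-[(1Z,5Z)-2-{[(tert-butyldiphenylsilyl)oxy]methyl}-8-hydroxy-6-methylocta-1,5-dien-1-yl]furan-2(5H)-one
Conditions: CSA (10 mol%), MeOH/CH2Cl2, 0 °C
Reagents that add atoms: none
Why: acid-catalysed methanolysis removes a primary TBS ether much faster than a TBDPS ether and is non-basic, so the base-labile C6–H of the butenolide is not at risk.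

**Step 14**
Reactants: 22 (5R)-3-(bromomethyl)-5-[(1Z,5Z)-2-{[(tert-butyldiphenylsilyl)oxy]methyl}-8-hydroxy-6-methylocta-1,5-dien-1-yl]furan-2(5H)-one
Product: 23 (3Z,7Z)-8-[(2R)-4-(bromomethyl)-5-oxo-2,5-dihydrofuran-2-yl]-7-{[(tert-butyldiphenylsilyl)oxy]methyl}-3-methylocta-3,7-dienal
Conditions: Dess–Martin periodinane, NaHCO3, CH2Cl2, 0 °C; short silica plug, used at once
Reagents that add atoms: none
Why: buffered Dess–Martin oxidation gives the β,γ-unsaturated aldehyde without moving the C1=C10 olefin into conjugation.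

**Step 15**
Reactants: 23 (3Z,7Z)-8-[(2R)-4-(bromomethyl)-5-oxo-2,5-dihydrofuran-2-yl]-7-{[(tert-butyldiphenylsilyl)oxy]methyl}-3-methylocta-3,7-dienal
Product: 25 (3aR,4S,6Z,10Z,11aR)-10-{[(tert-butyldiphenylsilyl)oxy]methyl}-4-hydroxy-6-methyl-3-methylidene-3a,4,5,8,9,11a-hexahydrocyclodeca[b]furan-2(3H)-one, via allylchromium(III) dichloride 24 (not isolated)
Conditions: CrCl2 (10 equiv), THF, rt, syringe-pump addition of 23 to about 2 mM; aq. NH4Cl
Reagents that add atoms: chromium(II) chloride, Cl[Cr]Cl (chromium and chlorine of 24 only; no atom stays in 25)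
Why: CrCl2 inserts into the allylic C13–Br bond of the 3-(bromomethyl)butenolide to give allylchromium(III) 24, which adds through its γ-carbon C7 to the tethered C8 aldehyde in a six-membered chair (Zimmerman–Traxler) transition state and moves the double bond to C11=C13. The closest known reactions are Nozaki–Hiyama (chromium Barbier) allylations of aldehydes with 2-(bromomethyl)alk-2-enoates, including their intramolecular use for ten-membered germacranolide rings, and Barbier additions of 3-(bromomethyl)furan-2(5H)-ones through the ring γ-carbon. The ten-membered carbocycle closes by 10-exo-trig attack on the aldehyde carbon (new bond C7–C8, SE2′ at the allyl unit) onto the already closed γ-lactone. C7 is controlled by C6: bond formation anti to the C5 alkenyl substituent gives the trans-fused lactone; C8 is controlled by the chair with C9 equatorial and an allyl geometry that the lactone ring locks (C6 trans to C13, an E-crotyl-type donor), which should give the anti C7/C8 array, i.e. the 8α-alcohol. The step needs γ- over α-attack, which is inherent to ester-substituted allylchromium reagents, and ring closure over oligomerisation and simple C–Br reduction, which slow addition to excess CrCl2 at high dilution, the cis-disposed C9 and C2 arms of the (Z)-C1=C10 olefin and the rigid butenolide should secure.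

**Step 16**
Reactants: 26 [(tert-butyldimethylsilyl)oxy]acetaldehyde; 27 ethyl 2-(triphenyl-λ5-phosphanylidene)propanoate
Product: 28 ethyl (2E)-4-[(tert-butyldimethylsilyl)oxy]-2-methylbut-2-enoate
Conditions: CH2Cl2, rt
Reagents that add atoms: none
Why: Wittig olefination with a stabilised α-methyl ylide is E-selective.

**Step 17**
Reactants: 28 ethyl (2E)-4-[(tert-butyldimethylsilyl)oxy]-2-methylbut-2-enoate
Product: 29 (2E)-4-[(tert-butyldimethylsilyl)oxy]-2-methylbut-2-enoic acid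
Conditions: LiOH, THF/H2O, rt; 1 M HCl to pH 4, 0 °C
Reagents that add atoms: lithium hydroxide, [Li+].[OH-]
Why: saponification of the ethyl ester leaves the primary TBS ether and the E olefin intact under a brief, cold acidification.

**Step 18**
Reactants: 25 (3aR,4S,6Z,10Z,11aR)-10-{[(tert-butyldiphenylsilyl)oxy]methyl}-4-hydroxy-6-methyl-3-methylidene-3a,4,5,8,9,11a-hexahydrocyclodeca[b]furan-2(3H)-one; 29 (2E)-4-[(tert-butyldimethylsilyl)oxy]-2-methylbut-2-enoic acid
Product: 30 (3aR,4S,6Z,10Z,11aR)-10-{[(tert-butyldiphenylsilyl)oxy]methyl}-6-methyl-3-methylidene-2-oxo-2,3,3a,4,5,8,9,11a-octahydrocyclodeca[b]furan-4-yl (2E)-4-[(tert-butyldimethylsilyl)oxy]-2-methylbut-2-enoate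
Conditions: DIC, DMAP (20 mol%), CH2Cl2, 0 °C → rt
Reagents that add atoms: none
Why: Steglich-type esterification acylates the C8 hydroxyl with retention at C8 and, once done, blocks 6,12 → 8,12 translactonisation.

**Step 19**
Reactants: 30 (3aR,4S,6Z,10Z,11aR)-10-{[(tert-butyldiphenylsilyl)oxy]methyl}-6-methyl-3-methylidene-2-oxo-2,3,3a,4,5,8,9,11a-octahydrocyclodeca[b]furan-4-yl (2E)-4-[(tert-butyldimethylsilyl)oxy]-2-methylbut-2-enoate
Product: 31 (3S,3aR,4S,6Z,10Z,11aR)-10-{[(tert-butyldiphenylsilyl)oxy]methyl}-3,6-dimethyl-2-oxo-2,3,3a,4,5,8,9,11a-octahydrocyclodeca[b]furan-4-yl (2E)-4-[(tert-butyldimethylsilyl)oxy]-2-methylbut-2-enoate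
Conditions: NaBH4, MeOH, 0 °C
Reagents that add atoms: none
Why: chemoselective 1,4-reduction of the exocyclic α-methylene lactone (the trisubstituted tiglate-type ester is inert) followed by protonation of the lactone enolate should give the 11α-methyl (11βH) epimer, as is usual for 6α,12-germacranolides and as is thermodynamically favoured, the methyl lying anti to the C8 substituent.

**Step 20**
Reactants: 31 (3S,3aR,4S,6Z,10Z,11aR)-10-{[(tert-butyldiphenylsilyl)oxy]methyl}-3,6-dimethyl-2-oxo-2,3,3a,4,5,8,9,11a-octahydrocyclodeca[b]furan-4-yl (2E)-4-[(tert-butyldimethylsilyl)oxy]-2-methylbut-2-enoate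
Product: 32 (3S,3aR,4S,6Z,10Z,11aR)-10-(hydroxymethyl)-3,6-dimethyl-2-oxo-2,3,3a,4,5,8,9,11a-octahydrocyclodeca[b]furan-4-yl (2E)-4-hydroxy-2-methylbut-2-enoate
Conditions: HF·pyridine, pyridine/THF, 0 °C → rt
Reagents that add atoms: none
Why: fluoride-mediated cleavage of both primary silyl ethers under non-basic conditions avoids acyl migration and lactone opening; no stereocentre is touched.

**Compound list**

1 | 4-[(tert-butyldimethylsilyl)oxy]but-1-yne | C#CCCO[Si](C)(C)C(C)(C)C | starting material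
2 | lithium 4-[(tert-butyldimethylsilyl)oxy]but-1-yn-1-ide | [Li]C#CCCO[Si](C)(C)C(C)(C)C | intermediate
3 | methyl 5-[(tert-butyldimethylsilyl)oxy]pent-2-ynoate | COC(=O)C#CCCO[Si](C)(C)C(C)(C)C | intermediate
4 | methyl (2Z)-5-[(tert-butyldimethylsilyl)oxy]-3-methylpent-2-enoate | COC(=O)/C=C(C)\CCO[Si](C)(C)C(C)(C)C | intermediate
5 | (2Z)-5-[(tert-butyldimethylsilyl)oxy]-3-methylpent-2-en-1-ol | OC/C=C(C)\CCO[Si](C)(C)C(C)(C)C | intermediate
6 | (3Z)-5-bromo-1-[(tert-butyldimethylsilyl)oxy]-3-methylpent-3-ene | BrC/C=C(C)\CCO[Si](C)(C)C(C)(C)C | intermediate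
7 | 1-(trimethylsilyl)propyne | CC#C[Si](C)(C)C | starting material
8 | 3-lithio-1-(trimethylsilyl)propyne | [Li]CC#C[Si](C)(C)C | intermediate
9 | (3Z)-1-[(tert-butyldimethylsilyl)oxy]-3-methyl-8-(trimethylsilyl)oct-3-en-7-yne | C[Si](C)(C)C#CCC/C=C(C)\CCO[Si](C)(C)C(C)(C)C | intermediate
10 | (3Z)-1-[(tert-butyldimethylsilyl)oxy]-3-methyloct-3-en-7-yne | C#CCC/C=C(C)\CCO[Si](C)(C)C(C)(C)C | intermediate
11 | (E)-but-2-enal (crotonaldehyde) | C/C=C/C=O | starting material
12 | methyl[(5Z)-8-[(tert-butyldimethylsilyl)oxy]-6-methyloct-5-en-1-yn-1-yl]zinc | C[Zn]C#CCC/C=C(C)\CCO[Si](C)(C)C(C)(C)C | intermediate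
13 | (2E,4S,9Z)-12-[(tert-butyldimethylsilyl)oxy]-10-methyldodeca-2,9-dien-5-yn-4-ol | C/C=C/[C@H](O)C#CCC/C=C(C)\CCO[Si](C)(C)C(C)(C)C | intermediate
14 | sodium cyclic alkenyl(alkoxy)bis(2-methoxyethoxy)aluminate from 13 (Al on C4 of the chain, O–Al chelate) | [Na+].C/C=C/[C@@H]1O[Al-](OCCOC)(OCCOC)C(CC/C=C(C)\CCO[Si](C)(C)C(C)(C)C)=C1 | intermediate
15 | (2E,4S,5Z,9Z)-12-[(tert-butyldimethylsilyl)oxy]-6-iodo-10-methyldodeca-2,5,9-trien-4-ol | C/C=C/[C@H](O)/C=C(I)/CC/C=C(C)\CCO[Si](C)(C)C(C)(C)C | intermediate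
16 | (2E,4S,5Z,9Z)-12-[(tert-butyldimethylsilyl)oxy]-6-(hydroxymethyl)-10-methyldodeca-2,5,9-trien-4-ol | C/C=C/[C@H](O)/C=C(CO)/CC/C=C(C)\CCO[Si](C)(C)C(C)(C)C | intermediate
17 | (2E,4S,5Z,9Z)-12-[(tert-butyldimethylsilyl)oxy]-6-{[(tert-butyldiphenylsilyl)oxy]methyl}-10-methyldodeca-2,5,9-trien-4-ol | C/C=C/[C@H](O)/C=C(CO[Si](c1ccccc1)(c1ccccc1)C(C)(C)C)/CC/C=C(C)\CCO[Si](C)(C)C(C)(C)C | intermediate
18 | 2-(bromomethyl)prop-2-enoic acid | OC(=O)C(=C)CBr | starting material
19 | 2-(bromomethyl)prop-2-enoyl chloride | ClC(=O)C(=C)CBr | intermediate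
20 | (2E,4S,5Z,9Z)-12-[(tert-butyldimethylsilyl)oxy]-6-{[(tert-butyldiphenylsilyl)oxy]methyl}-10-methyldodeca-2,5,9-trien-4-yl 2-(bromomethyl)prop-2-enoate | C/C=C/[C@H](OC(=O)C(=C)CBr)/C=C(CO[Si](c1ccccc1)(c1ccccc1)C(C)(C)C)/CC/C=C(C)\CCO[Si](C)(C)C(C)(C)C | intermediate
21 | (5R)-3-(bromomethyl)-5-[(1Z,5Z)-8-[(tert-butyldimethylsilyl)oxy]-2-{[(tert-butyldiphenylsilyl)oxy]methyl}-6-methylocta-1,5-dien-1-yl]furan-2(5H)-one | CC(C)(C)[Si](C)(C)OCC/C(C)=C\CC/C(CO[Si](c1ccccc1)(c1ccccc1)C(C)(C)C)=C/[C@H]1OC(=O)C(CBr)=C1 | intermediate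
22 | (5R)-3-(bromomethyl)-5-[(1Z,5Z)-2-{[(tert-butyldiphenylsilyl)oxy]methyl}-8-hydroxy-6-methylocta-1,5-dien-1-yl]furan-2(5H)-one | OCC/C(C)=C\CC/C(CO[Si](c1ccccc1)(c1ccccc1)C(C)(C)C)=C/[C@H]1OC(=O)C(CBr)=C1 | intermediate
23 | (3Z,7Z)-8-[(2R)-4-(bromomethyl)-5-oxo-2,5-dihydrofuran-2-yl]-7-{[(tert-butyldiphenylsilyl)oxy]methyl}-3-methylocta-3,7-dienal | O=CC/C(C)=C\CC/C(CO[Si](c1ccccc1)(c1ccccc1)C(C)(C)C)=C/[C@H]1OC(=O)C(CBr)=C1 | intermediate
24 | allylchromium(III) dichloride from 23 (Cr on the former CH2Br carbon) | O=CC/C(C)=C\CC/C(CO[Si](c1ccccc1)(c1ccccc1)C(C)(C)C)=C/[C@H]1OC(=O)C(C[Cr](Cl)Cl)=C1 | intermediate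
25 | (3aR,4S,6Z,10Z,11aR)-10-{[(tert-butyldiphenylsilyl)oxy]methyl}-4-hydroxy-6-methyl-3-methylidene-3a,4,5,8,9,11a-hexahydrocyclodeca[b]furan-2(3H)-one | C/C1=C/CC/C(CO[Si](c3ccccc3)(c3ccccc3)C(C)(C)C)=C/[C@H]2OC(=O)C(=C)[C@@H]2[C@@H](O)C1 | intermediate
26 | [(tert-butyldimethylsilyl)oxy]acetaldehyde | O=CCO[Si](C)(C)C(C)(C)C | starting material
27 | ethyl 2-(triphenyl-λ5-phosphanylidene)propanoate | CCOC(=O)C(C)=P(c1ccccc1)(c1ccccc1)c1ccccc1 | starting material
28 | ethyl (2E)-4-[(tert-butyldimethylsilyl)oxy]-2-methylbut-2-enoate | CCOC(=O)/C(C)=C/CO[Si](C)(C)C(C)(C)C | intermediate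
29 | (2E)-4-[(tert-butyldimethylsilyl)oxy]-2-methylbut-2-enoic acid | OC(=O)/C(C)=C/CO[Si](C)(C)C(C)(C)C | intermediate
30 | (3aR,4S,6Z,10Z,11aR)-10-{[(tert-butyldiphenylsilyl)oxy]methyl}-6-methyl-3-methylidene-2-oxo-2,3,3a,4,5,8,9,11a-octahydrocyclodeca[b]furan-4-yl (2E)-4-[(tert-butyldimethylsilyl)oxy]-2-methylbut-2-enoate | C/C1=C/CC/C(CO[Si](c3ccccc3)(c3ccccc3)C(C)(C)C)=C/[C@H]2OC(=O)C(=C)[C@@H]2[C@@H](OC(=O)/C(C)=C/CO[Si](C)(C)C(C)(C)C)C1 | intermediate
31 | (3S,3aR,4S,6Z,10Z,11aR)-10-{[(tert-butyldiphenylsilyl)oxy]methyl}-3,6-dimethyl-2-oxo-2,3,3a,4,5,8,9,11a-octahydrocyclodeca[b]furan-4-yl (2E)-4-[(tert-butyldimethylsilyl)oxy]-2-methylbut-2-enoate | C/C1=C/CC/C(CO[Si](c3ccccc3)(c3ccccc3)C(C)(C)C)=C/[C@H]2OC(=O)[C@@H](C)[C@@H]2[C@@H](OC(=O)/C(C)=C/CO[Si](C)(C)C(C)(C)C)C1 | intermediate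
32 | (3S,3aR,4S,6Z,10Z,11aR)-10-(hydroxymethyl)-3,6-dimethyl-2-oxo-2,3,3a,4,5,8,9,11a-octahydrocyclodeca[b]furan-4-yl (2E)-4-hydroxy-2-methylbut-2-enoate | C/C1=C/CC/C(CO)=C/[C@H]2OC(=O)[C@@H](C)[C@@H]2[C@@H](OC(=O)/C(C)=C/CO)C1 | target

**Step count and risks**

Total step count: 20. Longest linear sequence: 18 (steps 1–15 and 18–20); steps 16–17 make the side-chain acid.

Steps most likely to fail:

1. Step 15 (macrocyclic allylation). Oligomerisation or plain reduction of the C–Br bond may outrun ring closure, and the tether may force the aldehyde substituent axial (boat-like or non-chelated addition), so that the hydroxyl is delivered to the wrong face of C8. Fallback, setting out from aldehyde 23: the same closure is accepted with the opposite C8 configuration, giving (3aR,4R,6Z,10Z,11aR)-10-{[(tert-butyldiphenylsilyl)oxy]methyl}-4-hydroxy-6-methyl-3-methylidene-3a,4,5,8,9,11a-hexahydrocyclodeca[b]furan-2(3H)-one F1. The C8 centre is then corrected by an invertive Mitsunobu esterification with acid 29 (PPh3, DIAD, toluene, 0 °C → rt), which forms the C8–O ester bond and the 8α configuration in one operation and rejoins the route at ester 30.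

2. Step 12 (metathesis to the bromomethyl butenolide). The hindered, electron-poor bromomethyl acrylate may turn over slowly, and the allylic bromide may deactivate the ruthenium carbene. Fallback, setting out from alcohol 17 and acid 18: the bromide is installed after the ring is closed.
   - Acid 18 is treated with 4-methoxybenzyl alcohol and NaH in THF to give 2-{[(4-methoxybenzyl)oxy]methyl}prop-2-enoic acid F2.
   - DIC/DMAP coupling with 17 gives the ester (2E,4S,5Z,9Z)-12-[(tert-butyldimethylsilyl)oxy]-6-{[(tert-butyldiphenylsilyl)oxy]methyl}-10-methyldodeca-2,5,9-trien-4-yl 2-{[(4-methoxybenzyl)oxy]methyl}prop-2-enoate F3.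
   - Metathesis of this halogen-free acrylate with Grubbs II gives (5R)-5-[(1Z,5Z)-8-[(tert-butyldimethylsilyl)oxy]-2-{[(tert-butyldiphenylsilyl)oxy]methyl}-6-methylocta-1,5-dien-1-yl]-3-{[(4-methoxybenzyl)oxy]methyl}furan-2(5H)-one F4.
   - DDQ in buffered CH2Cl2 frees the alcohol (5R)-5-[(1Z,5Z)-8-[(tert-butyldimethylsilyl)oxy]-2-{[(tert-butyldiphenylsilyl)oxy]methyl}-6-methylocta-1,5-dien-1-yl]-3-(hydroxymethyl)furan-2(5H)-one F5.
   - Appel bromination (CBr4, PPh3, 0 °C) returns to bromide 21.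

3. Step 7 (asymmetric alkynylation). Zinc acetylide formation from an unactivated alkyl alkyne may be slow and face selection with a small enal may be poor, with aldehyde self-condensation competing. Fallback, setting out from alkyne 10: the stereocentre is set by reduction instead of addition. Lithiation (n-BuLi, THF, −78 °C) and addition to crotonaldehyde 11 gives racemic (2E,9Z)-12-[(tert-butyldimethylsilyl)oxy]-10-methyldodeca-2,9-dien-5-yn-4-ol F6. MnO2 in CH2Cl2 oxidises it to the ynone (2E,9Z)-12-[(tert-butyldimethylsilyl)oxy]-10-methyldodeca-2,9-dien-5-yn-4-one F7. Midland reduction with (S)-Alpine-Borane, in which the alkynyl group acts as the small substituent, should then give the 4S alcohol 13.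

**Further compounds**

F1 | step 15 | (3aR,4R,6Z,10Z,11aR)-10-{[(tert-butyldiphenylsilyl)oxy]methyl}-4-hydroxy-6-methyl-3-methylidene-3a,4,5,8,9,11a-hexahydrocyclodeca[b]furan-2(3H)-one | C/C1=C/CC/C(CO[Si](c3ccccc3)(c3ccccc3)C(C)(C)C)=C/[C@H]2OC(=O)C(=C)[C@@H]2[C@H](O)C1
F2 | step 12 | 2-{[(4-methoxybenzyl)oxy]methyl}prop-2-enoic acid | COc1ccc(COCC(=C)C(=O)O)cc1
F3 | step 12 | (2E,4S,5Z,9Z)-12-[(tert-butyldimethylsilyl)oxy]-6-{[(tert-butyldiphenylsilyl)oxy]methyl}-10-methyldodeca-2,5,9-trien-4-yl 2-{[(4-methoxybenzyl)oxy]methyl}prop-2-enoate | C/C=C/[C@H](OC(=O)C(=C)COCc1ccc(OC)cc1)/C=C(CO[Si](c1ccccc1)(c1ccccc1)C(C)(C)C)/CC/C=C(C)\CCO[Si](C)(C)C(C)(C)C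
F4 | step 12 | (5R)-5-[(1Z,5Z)-8-[(tert-butyldimethylsilyl)oxy]-2-{[(tert-butyldiphenylsilyl)oxy]methyl}-6-methylocta-1,5-dien-1-yl]-3-{[(4-methoxybenzyl)oxy]methyl}furan-2(5H)-one | CC(C)(C)[Si](C)(C)OCC/C(C)=C\CC/C(CO[Si](c1ccccc1)(c1ccccc1)C(C)(C)C)=C/[C@H]1OC(=O)C(COCc2ccc(OC)cc2)=C1
F5 | step 12 | (5R)-5-[(1Z,5Z)-8-[(tert-butyldimethylsilyl)oxy]-2-{[(tert-butyldiphenylsilyl)oxy]methyl}-6-methylocta-1,5-dien-1-yl]-3-(hydroxymethyl)furan-2(5H)-one | CC(C)(C)[Si](C)(C)OCC/C(C)=C\CC/C(CO[Si](c1ccccc1)(c1ccccc1)C(C)(C)C)=C/[C@H]1OC(=O)C(CO)=C1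
F6 | step 7 | racemic (2E,9Z)-12-[(tert-butyldimethylsilyl)oxy]-10-methyldodeca-2,9-dien-5-yn-4-ol | C/C=C/C(O)C#CCC/C=C(C)\CCO[Si](C)(C)C(C)(C)C
F7 | step 7 | (2E,9Z)-12-[(tert-butyldimethylsilyl)oxy]-10-methyldodeca-2,9-dien-5-yn-4-one | C/C=C/C(=O)C#CCC/C=C(C)\CCO[Si](C)(C)C(C)(C)C
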